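**Reading times.** The readings fall at 0.60 min in Friday's flask and 2.5 min in Monday's. Both flasks receive the same enzyme charge, but Monday's receives it in portions.

common to all: starting material 0.10 M

| run | enzyme | remark | time |
|---|---|---|---|
| epsilon | 12 µM (in portions, 4) | run made earlier; portions every 40 s |  |
| beta | 50 µM (in portions, 4) | run made earlier; portions every 40 s |  |
| Friday's | 25 µM | everything together at the start | 0.60 min |
| Monday's | 25 µM (in portions, 4) | the portions of enzyme follow each other after 40 s, the first at the start | 2.5 min |

- epsilon (time / min: product / %, starting material / %): 0.333: 26.6, 74.0; 0.667: 40.4, 59.1; 1.00: 56.8, 43.1; 1.33: 64.4, 35.2; 2.00: 76.5, 23.0; 2.50: 82.5, 18.9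
- beta (time / min: product / %, starting material / %): 0.167: 41.7, 57.6; 0.417: 62.1, 38.2; 0.667: 71.1, 28.5; 1.00: 80.7, 19.1; 1.50: 87.2, 12.5; 2.00: 90.6, 9.9; 2.50: 93.1, 7.0

(readings scatter by 0.3 percentage points)

1. the winner by amount of product, in percent of the starting material charged; "neither" if no more than 2 percentage points parts them (Friday's / Monday's / neither)
2. how much product is there at the end, in percent of the starting material charged: Friday's
3. how much product is there at the end, in percent of the starting material charged: Monday's

- the numbers in the tables scatter with a standard deviation of 0.3 percentage points

**Carried quantity.** Let S be the enzyme concentration summed over time. Once the last portion is in, S is the whole charge times the reading time less the mean delay of the portions, here 60.0 s. Friday's flask reaches 15.0 µM·min. Monday's flask reaches 37.5 µM·min; this exposure is the field's normalised time. In the earlier runs, at this starting concentration, near-equal S gives near-equal product: epsilon has 40.4% at 2.00 µM·min, and beta has 41.7% at 2.09 µM·min.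

**What will stand.** Two epsilon readings stand at 12.0 µM·min and 18.0 µM·min. Friday's S lies half way between them, so this reckoning expects 79.5% product. Monday's S lies between two beta readings, 31.2 µM·min and 50.0 µM·min, which gives 88.3%.

**Not to touch.** The reading times stay as they are, because Monday's lead rests on its larger S.

**The forecast.** It names Monday's, with 83% for Friday's flask and 88% for Monday's. Its ground is “a burst that quickly fades”. Its Friday figure stands above this reckoning.

**The flask.** Monday's flask ends at 88.7% and Friday's at 79.7%, with S at 37.5 µM·min against 15.0 µM·min and enzyme at 100% and 100% of charge. starting material + enzyme → product + enzyme, rate k1*[starting material]^2.5*[enzyme]/(1 + ([starting material]/Kh1)^2.5) (0.170 M, k = 2.40 × 10⁵ M⁻²·⁵ s⁻¹)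

Monday's flask read at 4.0 min reaches 75.0 µM·min, equal to 75.0 µM·min at beta's last reading, and holds 92.8% product against beta's 93.1%.

All runs were generated by integration for substances that don't exist; the scatter is artificial.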